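**Strategy.** The target is a longipin-2-en-1-one (C1 ketone, C2=C3, C4, C5, C6 gem-dimethyl, C7–C9 oxygenated, C10 C–Me, C11). Everything rests on disconnecting C1–C11, the bond from the enone carbonyl to the cyclobutane. The precursor is a bicyclo[4.1.1]octenone, built by intramolecular vinylketene–diene [2+2] cycloaddition, in which C11 is the non-enolisable cyclobutanone carbon (as N-tosylhydrazone) and C1 is a (Z)-enal on C4, held cis-1,3 to C11 across the four-membered ring C4–C5–C11–C10. An acyl radical at C1 adds to C11; loss of sulfinate and N2 leaves the bridgehead C–H, closing the cyclohexenone ring (C1, C2, C3, C4, C10, C11) in one operation.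

Key step: step 12

Remark on numbering: longipinane numbers are used for all cyclised compounds; ring A = cyclohexenone (C1, C2, C3, C4, C10, C11), ring B = cyclobutane (C4, C5, C11, C10), ring C = seven-membered ring (C5 to C11). CIP descriptors in the names were assigned by hand; the SMILES are definitive.

Assumption: the L-tryptophan-derived oxazaborolidinone of step 6 is taken to deliver the (5R)-alcohol; should the opposite sense be found, the D-tryptophan-derived catalyst is used.

Step 1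
Reactants: 1 but-2-yn-1-ol
Product: 2 (2Z)-3-iodobut-2-en-1-ol
Conditions: NaAlH2(OCH2CH2OCH3)2 (Red-Al), THF, 0 °C to rt; then I2, −78 to 0 °C
Reagents that add atoms: iodine, II
Why: Alkoxide-directed trans-hydroalumination of the propargylic alcohol puts aluminium on C3, and iodinolysis with retention should give the (Z)-vinyl iodide (hydroalumination–iodination).

Step 2
Reactants: 2 (2Z)-3-iodobut-2-en-1-ol
Product: 3 tert-butyl{[(2Z)-3-iodobut-2-en-1-yl]oxy}dimethylsilane
Conditions: TBSCl, imidazole, CH2Cl2, 0 °C to rt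
Reagents that add atoms: tert-butyldimethylsilyl chloride, CC(C)(C)[Si](C)(C)Cl
Why: Routine silylation of a primary alcohol, needed so that only the neopentyl hydroxyl is free for the later oxidation.

Step 3
Reactants: 3 tert-butyl{[(2Z)-3-iodobut-2-en-1-yl]oxy}dimethylsilane; 4 2,2-dimethylbut-3-en-1-ol
Product: 5 (3E,5Z)-7-[(tert-butyldimethylsilyl)oxy]-2,2,5-trimethylhepta-3,5-dien-1-ol
Conditions: Pd(OAc)2 (5 mol %), K2CO3, nBu4NCl, DMF, 60 °C
Reagents that add atoms: none
Why: Mizoroki–Heck coupling: the alkenylpalladium adds to the terminal CH2, the quaternary carbon leaves only one β-hydrogen for syn-elimination, so the (E)-alkene should form with the (Z)-geometry of the iodide retained.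

Step 4
Reactants: 5 (3E,5Z)-7-[(tert-butyldimethylsilyl)oxy]-2,2,5-trimethylhepta-3,5-dien-1-ol
Product: 6 (3E,5Z)-7-[(tert-butyldimethylsilyl)oxy]-2,2,5-trimethylhepta-3,5-dienal
Conditions: Dess–Martin periodinane, CH2Cl2, rt
Reagents that add atoms: none
Why: Dess–Martin oxidation of the neopentyl alcohol; the α-quaternary aldehyde can neither enolise nor move into conjugation.

Step 5
Reactants: 7 methyl tiglate
Product: 8 tert-butyl{[(1Z)-1-methoxy-2-methylbuta-1,3-dien-1-yl]oxy}dimethylsilane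
Conditions: LDA, THF/DMPU, −78 °C; then TBSCl
Reagents that add atoms: tert-butyldimethylsilyl chloride, CC(C)(C)[Si](C)(C)Cl
Why: Kinetic γ-deprotonation of the enoate and O-silylation of the dienolate should give the silyl dienol ether (vinylogous silyl ketene acetal); its C1=C2 geometry is not transferred to the product.

Step 6
Reactants: 6 (3E,5Z)-7-[(tert-butyldimethylsilyl)oxy]-2,2,5-trimethylhepta-3,5-dienal; 8 tert-butyl{[(1Z)-1-methoxy-2-methylbuta-1,3-dien-1-yl]oxy}dimethylsilane
Product: 9 methyl (2E,5R,7E,9Z)-11-[(tert-butyldimethylsilyl)oxy]-5-hydroxy-2,6,6,9-tetramethylundeca-2,7,9-trienoate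
Conditions: (S)-4-(indol-3-ylmethyl)-2-phenyl-3-tosyl-1,3,2-oxazaborolidin-5-one (30 mol %, from N-tosyl-L-tryptophan and PhBCl2), iPrOH, EtCN, −78 °C
Reagents that add atoms: none
Why: Catalytic asymmetric vinylogous Mukaiyama aldol reaction: γ-attack of the dienol ether gives the (E)-enoate, and the chiral boron Lewis acid should set the C5 carbinol (the future C7) as R by shielding one face of the aldehyde.

Step 7
Reactants: 9 methyl (2E,5R,7E,9Z)-11-[(tert-butyldimethylsilyl)oxy]-5-hydroxy-2,6,6,9-tetramethylundeca-2,7,9-trienoate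
Product: 10 methyl (2E,5R,7E,9Z)-5,11-bis[(tert-butyldimethylsilyl)oxy]-2,6,6,9-tetramethylundeca-2,7,9-trienoate
Conditions: TBSOTf, 2,6-lutidine, CH2Cl2, −78 to 0 °C
Reagents that add atoms: tert-butyldimethylsilyl triflate, CC(C)(C)[Si](C)(C)OS(=O)(=O)C(F)(F)F
Why: Silylation of the hindered neopentyl secondary alcohol with the reactive silyl triflate.

Step 8
Reactants: 10 methyl (2E,5R,7E,9Z)-5,11-bis[(tert-butyldimethylsilyl)oxy]-2,6,6,9-tetramethylundeca-2,7,9-trienoate
Product: 11 (2E,5R,7E,9Z)-5,11-bis[(tert-butyldimethylsilyl)oxy]-2,6,6,9-tetramethylundeca-2,7,9-trienoic acid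
Conditions: LiOH, THF/MeOH/H2O, 45 °C; then 1 M HCl to pH 4, 0 °C
Reagents that add atoms: lithium hydroxide, [Li+].[OH-]
Why: Saponification of the methyl ester; both silyl ethers should survive aqueous hydroxide and the brief, cold acidification.

Step 9
Reactants: 11 (2E,5R,7E,9Z)-5,11-bis[(tert-butyldimethylsilyl)oxy]-2,6,6,9-tetramethylundeca-2,7,9-trienoic acid
Product: 14 4-[(tert-butyldimethylsilyl)oxy]-8-{(2Z)-4-[(tert-butyldimethylsilyl)oxy]but-2-en-2-yl}-1,5,5-trimethylbicyclo[4.1.1]oct-2-en-7-one (silyloxy group on the side of C8; butenyl group pointing away from the four-carbon bridge; C7 = C11, C8 = C4, C4 = C7 of the target), via acid chloride 12 (not isolated), via vinylketene 13 (not isolated)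
Conditions: 1-chloro-N,N,2-trimethylprop-1-en-1-amine, CH2Cl2, 0 °C to rt; then slow addition to Et3N, toluene, 110 °C, 0.005 M
Reagents that add atoms: none
Why: Intramolecular [2+2] cycloaddition of a vinylketene (from γ-deprotonation of the enoyl chloride, as in the geranoyl chloride to chrysanthenone cyclisation) with the near double bond of the diene: the ketene carbonyl carbon (C11) should bond to the diene terminus C5 and the α-carbon C10 to C4, where allylic stabilisation develops, giving the bridged ketone with C10 quaternary; the E-alkene places the butenyl group on C4 anti to the tether, and allylic 1,3-strain across the (Z)-C8=C9 bond (H-7 inside, OSi outside) should steer the diene to the face that leaves the C7–O bond on the side of C4.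

Step 10
Reactants: 14 bicyclic cyclobutanone
Product: 15 N'-{4-[(tert-butyldimethylsilyl)oxy]-8-[(2Z)-4-hydroxybut-2-en-2-yl]-1,5,5-trimethylbicyclo[4.1.1]oct-2-en-7-ylidene}-4-methylbenzenesulfonohydrazide (configuration as 14; C=N isomers not separated)
Conditions: TsNHNH2, camphorsulfonic acid (10 mol %), MeOH, 0 °C to rt
Reagents that add atoms: p-toluenesulfonyl hydrazide, Cc1ccc(cc1)S(=O)(=O)NN
Why: Hydrazone condensation at the strained, non-enolisable cyclobutanone, with acid methanolysis of the primary allylic silyl ether in the same pot; the hindered secondary silyl ether at C7 should survive.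

Step 11
Reactants: 15 tosylhydrazone allylic alcohol
Product: 16 (2Z)-3-{4-[(tert-butyldimethylsilyl)oxy]-1,5,5-trimethyl-7-(2-tosylhydrazinylidene)bicyclo[4.1.1]oct-2-en-8-yl}but-2-enal (configuration as 14)
Conditions: MnO2, CH2Cl2, rt; used crude
Reagents that add atoms: none
Why: Chemoselective MnO2 oxidation of the only free (allylic, primary) alcohol, which should keep the (Z)-geometry as in nerol to neral.

Step 12
Reactants: 16 (Z)-enal tosylhydrazone
Product: 19 (4R,5S,7R,10R,11R)-7-[(tert-butyldimethylsilyl)oxy]longipina-2,8-dien-1-one, via cyclised tosylhydrazine 17 (not isolated), via diazene 18 (not isolated)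
Conditions: (nBu4N)4[W10O32] (2 mol %), 390 nm LEDs, MeCN, 0.01 M, rt; then Et3N, 60 °C
Reagents that add atoms: none
Why: Proposed new method: photoexcited decatungstate abstracts the formyl hydrogen of the (Z)-enal to give the σ-acyl radical at C1, which adds to the hydrazone carbon C11; back hydrogen transfer from the reduced polyoxotungstate gives N-alkyl-N'-tosylhydrazine 17, Et3N eliminates sulfinate to diazene 18, and loss of N2 leaves C11–H (closest known reaction types: decatungstate hydroacylation, and radical additions or cyclisations onto N-sulfonyl- and N-aziridinylhydrazones that end with loss of sulfinate and N2). Ring A (C1, C2, C3, C4, C10, C11) closes in the 6-exo-trig mode onto the C=N bond. The only new stereocenter, C11, is fixed by the ring: the acyl carbon can reach C11 only on the face it shares with C4, away from ring C. The step needs formyl C–H abstraction in preference to the C7–H and allylic C–H bonds, attack at carbon and not at nitrogen (6-exo versus 7-endo), and retention of the C2=C3 (Z)-geometry, since the (E)-isomer cannot cyclise; the weak, hydridic aldehyde C–H bond, the ring size and the σ-character of the acyl radical should secure these. Loss of N2 should make closure of the strained bicyclo[3.1.1]heptenone irreversible.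

Step 13
Reactants: 19 (4R,5S,7R,10R,11R)-7-[(tert-butyldimethylsilyl)oxy]longipina-2,8-dien-1-one
Product: 20 (4R,5S,7R,10R,11R)-7-hydroxylongipina-2,8-dien-1-one
Conditions: nBu4NF, AcOH (1:1), THF, 40 °C
Reagents that add atoms: none
Why: Fluoride cleavage of the hindered secondary silyl ether, buffered so that the enone is not exposed to base.

Step 14
Reactants: 20 (4R,5S,7R,10R,11R)-7-hydroxylongipina-2,8-dien-1-one; 21 angelic acid
Product: 23 (4R,5S,7R,10R,11R)-1-oxolongipina-2,8-dien-7-yl (2Z)-2-methylbut-2-enoate, via mixed anhydride 22 (not isolated)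
Conditions: 21, 2,4,6-trichlorobenzoyl chloride, Et3N, toluene, rt; then 20, 80 °C
Reagents that add atoms: none
Why: Yamaguchi-type esterification through the angelic 2,4,6-trichlorobenzoic mixed anhydride without a nucleophilic catalyst, which should acylate the hindered C7–OH with retention at C7 and without Z-to-E isomerisation to the tiglate.

Step 15
Reactants: 23 7-angelate dienone
Product: 24 (4R,5S,7S,8S,9S,10R,11R)-8,9-dihydroxy-1-oxolongipin-2-en-7-yl (2Z)-2-methylbut-2-enoate (8-OH and 9-OH on the face of C11, 7-O on the face of C4)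
Conditions: OsO4 (5 mol %), N-methylmorpholine N-oxide, acetone/H2O, 0 °C to rt
Reagents that add atoms: osmium tetroxide, O=[Os](=O)(=O)=O; N-methylmorpholine N-oxide, C[N+]1([O-])CCOCC1; water, O
Why: Upjohn syn-dihydroxylation of the isolated C8=C9 bond, which should react before the two conjugated double bonds, on the face anti to the allylic C7 acyloxy group (Kishi's rule), setting C8 and C9 cis to each other and trans to C7–O.

Step 16
Reactants: 24 8,9-diol 7-angelate; 25 (2R)-2-methylbutanoic acid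
Product: 26 (4R,5S,7S,8S,9S,10R,11R)-9-hydroxy-8-{[(2R)-2-methylbutanoyl]oxy}-1-oxolongipin-2-en-7-yl (2Z)-2-methylbut-2-enoate (target)
Conditions: 25 (1.1 equiv), DCC, DMAP (10 mol %), CH2Cl2, −20 to 0 °C
Reagents that add atoms: none
Why: Steglich esterification, which should be selective for C8–OH because C9–OH is neopentyl-like next to the quaternary C10; the mild conditions should preserve the α-stereocenter of the acid and the angelate geometry.

**Compound list**

1 | but-2-yn-1-ol | CC#CCO | starting material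
2 | (2Z)-3-iodobut-2-en-1-ol | C/C(I)=C/CO | intermediate
3 | tert-butyl{[(2Z)-3-iodobut-2-en-1-yl]oxy}dimethylsilane | C/C(I)=C/CO[Si](C)(C)C(C)(C)C | intermediate
4 | 2,2-dimethylbut-3-en-1-ol | C=CC(C)(C)CO | starting material
5 | (3E,5Z)-7-[(tert-butyldimethylsilyl)oxy]-2,2,5-trimethylhepta-3,5-dien-1-ol | OCC(C)(C)/C=C/C(C)=C\CO[Si](C)(C)C(C)(C)C | intermediate
6 | (3E,5Z)-7-[(tert-butyldimethylsilyl)oxy]-2,2,5-trimethylhepta-3,5-dienal | O=CC(C)(C)/C=C/C(C)=C\CO[Si](C)(C)C(C)(C)C | intermediate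
7 | methyl tiglate, methyl (2E)-2-methylbut-2-enoate | C/C=C(\C)C(=O)OC | starting material
8 | tert-butyl{[(1Z)-1-methoxy-2-methylbuta-1,3-dien-1-yl]oxy}dimethylsilane | C=C/C(C)=C(/OC)O[Si](C)(C)C(C)(C)C | intermediate
9 | methyl (2E,5R,7E,9Z)-11-[(tert-butyldimethylsilyl)oxy]-5-hydroxy-2,6,6,9-tetramethylundeca-2,7,9-trienoate | COC(=O)/C(C)=C/C[C@@H](O)C(C)(C)/C=C/C(C)=C\CO[Si](C)(C)C(C)(C)C | intermediate
10 | methyl (2E,5R,7E,9Z)-5,11-bis[(tert-butyldimethylsilyl)oxy]-2,6,6,9-tetramethylundeca-2,7,9-trienoate | COC(=O)/C(C)=C/C[C@@H](O[Si](C)(C)C(C)(C)C)C(C)(C)/C=C/C(C)=C\CO[Si](C)(C)C(C)(C)C | intermediate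
11 | (2E,5R,7E,9Z)-5,11-bis[(tert-butyldimethylsilyl)oxy]-2,6,6,9-tetramethylundeca-2,7,9-trienoic acid | OC(=O)/C(C)=C/C[C@@H](O[Si](C)(C)C(C)(C)C)C(C)(C)/C=C/C(C)=C\CO[Si](C)(C)C(C)(C)C | intermediate
12 | (2E,5R,7E,9Z)-5,11-bis[(tert-butyldimethylsilyl)oxy]-2,6,6,9-tetramethylundeca-2,7,9-trienoyl chloride | ClC(=O)/C(C)=C/C[C@@H](O[Si](C)(C)C(C)(C)C)C(C)(C)/C=C/C(C)=C\CO[Si](C)(C)C(C)(C)C | intermediate
13 | (3Z,5R,7E,9Z)-5,11-bis[(tert-butyldimethylsilyl)oxy]-2,6,6,9-tetramethylundeca-1,3,7,9-tetraen-1-one (vinylketene) | O=C=C(C)/C=C\[C@@H](O[Si](C)(C)C(C)(C)C)C(C)(C)/C=C/C(C)=C\CO[Si](C)(C)C(C)(C)C | intermediate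
14 | 4-[(tert-butyldimethylsilyl)oxy]-8-{(2Z)-4-[(tert-butyldimethylsilyl)oxy]but-2-en-2-yl}-1,5,5-trimethylbicyclo[4.1.1]oct-2-en-7-one, silyloxy group on the side of C8, butenyl group away from the four-carbon bridge | CC(C)(C)[Si](C)(C)O[C@@H]1C=C[C@@]2(C)C(=O)[C@H]([C@@H]2/C(C)=C\CO[Si](C)(C)C(C)(C)C)C1(C)C | intermediate
15 | N-tosylhydrazone of 14 with the primary allylic alcohol free | CC(C)(C)[Si](C)(C)O[C@@H]1C=C[C@@]2(C)C(=NNS(=O)(=O)c3ccc(C)cc3)[C@H]([C@@H]2/C(C)=C\CO)C1(C)C | intermediate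
16 | (Z)-enal N-tosylhydrazone, (2Z)-3-{4-[(tert-butyldimethylsilyl)oxy]-1,5,5-trimethyl-7-(2-tosylhydrazinylidene)bicyclo[4.1.1]oct-2-en-8-yl}but-2-enal | CC(C)(C)[Si](C)(C)O[C@@H]1C=C[C@@]2(C)C(=NNS(=O)(=O)c3ccc(C)cc3)[C@H]([C@@H]2/C(C)=C\C=O)C1(C)C | intermediate
17 | 7-[(tert-butyldimethylsilyl)oxy]-11-(2-tosylhydrazinyl)longipina-2,8-dien-1-one | CC(C)(C)[Si](C)(C)O[C@@H]1C=C[C@@]2(C)[C@]3(NNS(=O)(=O)c4ccc(C)cc4)C(=O)C=C(C)[C@H]2[C@@H]3C1(C)C | intermediate
18 | 7-[(tert-butyldimethylsilyl)oxy]-11-diazenyllongipina-2,8-dien-1-one | CC(C)(C)[Si](C)(C)O[C@@H]1C=C[C@@]2(C)[C@]3(N=N)C(=O)C=C(C)[C@H]2[C@@H]3C1(C)C | intermediate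
19 | (4R,5S,7R,10R,11R)-7-[(tert-butyldimethylsilyl)oxy]longipina-2,8-dien-1-one | CC(C)(C)[Si](C)(C)O[C@@H]1C=C[C@@]2(C)[C@@H]3C(=O)C=C(C)[C@H]2[C@@H]3C1(C)C | intermediate
20 | (4R,5S,7R,10R,11R)-7-hydroxylongipina-2,8-dien-1-one | O[C@@H]1C=C[C@@]2(C)[C@@H]3C(=O)C=C(C)[C@H]2[C@@H]3C1(C)C | intermediate
21 | angelic acid, (2Z)-2-methylbut-2-enoic acid | C/C=C(/C)C(=O)O | starting material
22 | (2Z)-2-methylbut-2-enoic 2,4,6-trichlorobenzoic anhydride | C/C=C(/C)C(=O)OC(=O)c1c(Cl)cc(Cl)cc1Cl | intermediate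
23 | (4R,5S,7R,10R,11R)-1-oxolongipina-2,8-dien-7-yl (2Z)-2-methylbut-2-enoate | C/C=C(/C)C(=O)O[C@@H]1C=C[C@@]2(C)[C@@H]3C(=O)C=C(C)[C@H]2[C@@H]3C1(C)C | intermediate
24 | (4R,5S,7S,8S,9S,10R,11R)-8,9-dihydroxy-1-oxolongipin-2-en-7-yl (2Z)-2-methylbut-2-enoate | C/C=C(/C)C(=O)O[C@@H]1[C@@H](O)[C@@H](O)[C@@]2(C)[C@@H]3C(=O)C=C(C)[C@H]2[C@@H]3C1(C)C | intermediate
25 | (2R)-2-methylbutanoic acid | CC[C@@H](C)C(=O)O | starting material
26 | (4R,5S,7S,8S,9S,10R,11R)-9-hydroxy-8-{[(2R)-2-methylbutanoyl]oxy}-1-oxolongipin-2-en-7-yl (2Z)-2-methylbut-2-enoate | C/C=C(/C)C(=O)O[C@@H]1[C@@H](OC(=O)[C@H](C)CC)[C@@H](O)[C@@]2(C)[C@@H]3C(=O)C=C(C)[C@H]2[C@@H]3C1(C)C | target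

**Step count.** Total: 16 steps. Longest linear sequence: 15 steps (1 → 2 → 3 → 5 → 6 → 9 → 10 → 11 → 14 → 15 → 16 → 19 → 20 → 23 → 24 → 26); step 5 is the side branch.

**Steps most likely to fail**

1. Step 12 (proposed new method). Hydrogen abstraction may occur at C7–H or at allylic positions instead of the formyl group; the acyl radical may also be quenched or lose its (Z)-geometry before it closes the strained ring, or add at nitrogen. Fallback with known chemistry, setting out from 14 and returning at 19: camphorsulfonic acid in MeOH removes the primary silyl ether to give the keto alcohol F1; MnO2 gives the keto enal F2; SmI2 (THF, t-BuOH, −78 °C) effects intramolecular ketyl–carbonyl (pinacol) coupling, forming the same C1–C11 bond, to give the 1,11-diol F3; MnO2 oxidises the allylic C1 hydroxyl to the 11-hydroxy enone F4; methyl chlorooxoacetate and DMAP give the tertiary methyl oxalate F5; Bu3SnH/AIBN in toluene at 110 °C removes the bridgehead oxygen by radical deoxygenation and gives 19.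

2. Step 9. A 1,5-hydrogen shift of H-7 onto the ketene carbon, ketene oligomerisation, or approach of the diene from the wrong face may outrun the cycloaddition, which has to close a seven-membered ring. Fallback, setting out from 11 and returning at 14: coupling with pyrrolidine (EDC, HOBt) gives the amide F6; Tf2O and 2,4,6-collidine in 1,2-dichloroethane at 80 °C generate the more electrophilic, non-dimerising vinylketeniminium ion, whose intramolecular [2+2] cycloaddition gives the cyclobutaniminium triflate F7; aqueous NaHCO3 hydrolyses it to 14.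

3. Step 15. Poor chemoselectivity: osmylation of the angelate double bond may compete with that of the hindered C8=C9 bond. Fallback, setting out from 20 and returning at 24: OsO4/N-methylmorpholine N-oxide on the free allylic alcohol (anti to C7–OH; only the enone competes) gives the 7,8,9-triol F8; 2,2-dimethoxypropane and pyridinium p-toluenesulfonate protect the cis-8,9-diol as the acetonide F9; angeloylation of C7–OH with mixed anhydride 22 gives the angelate acetonide F10; 80% aqueous AcOH at 40 °C removes the acetonide and gives 24.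

**Further compounds**

F1 | step 12 | 4-[(tert-butyldimethylsilyl)oxy]-8-[(2Z)-4-hydroxybut-2-en-2-yl]-1,5,5-trimethylbicyclo[4.1.1]oct-2-en-7-one | CC(C)(C)[Si](C)(C)O[C@@H]1C=C[C@@]2(C)C(=O)[C@H]([C@@H]2/C(C)=C\CO)C1(C)C
F2 | step 12 | (2Z)-3-{4-[(tert-butyldimethylsilyl)oxy]-1,5,5-trimethyl-7-oxobicyclo[4.1.1]oct-2-en-8-yl}but-2-enal | CC(C)(C)[Si](C)(C)O[C@@H]1C=C[C@@]2(C)C(=O)[C@H]([C@@H]2/C(C)=C\C=O)C1(C)C
F3 | step 12 | 7-[(tert-butyldimethylsilyl)oxy]longipina-2,8-diene-1,11-diol (either C1 epimer) | CC(C)(C)[Si](C)(C)O[C@@H]1C=C[C@@]2(C)[C@]3(O)C(O)C=C(C)[C@H]2[C@@H]3C1(C)C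
F4 | step 12 | 7-[(tert-butyldimethylsilyl)oxy]-11-hydroxylongipina-2,8-dien-1-one | CC(C)(C)[Si](C)(C)O[C@@H]1C=C[C@@]2(C)[C@]3(O)C(=O)C=C(C)[C@H]2[C@@H]3C1(C)C
F5 | step 12 | 7-[(tert-butyldimethylsilyl)oxy]-1-oxolongipina-2,8-dien-11-yl methyl oxalate | CC(C)(C)[Si](C)(C)O[C@@H]1C=C[C@@]2(C)[C@]3(OC(=O)C(=O)OC)C(=O)C=C(C)[C@H]2[C@@H]3C1(C)C
F6 | step 9 | (2E,5R,7E,9Z)-5,11-bis[(tert-butyldimethylsilyl)oxy]-2,6,6,9-tetramethyl-1-(pyrrolidin-1-yl)undeca-2,7,9-trien-1-one | O=C(/C(C)=C/C[C@@H](O[Si](C)(C)C(C)(C)C)C(C)(C)/C=C/C(C)=C\CO[Si](C)(C)C(C)(C)C)N1CCCC1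
F7 | step 9 | cyclobutaniminium triflate, pyrrolidinium ylidene analogue of 14 | CC(C)(C)[Si](C)(C)O[C@@H]1C=C[C@@]2(C)C(=[N+]3CCCC3)[C@H]([C@@H]2/C(C)=C\CO[Si](C)(C)C(C)(C)C)C1(C)C.[O-]S(=O)(=O)C(F)(F)F
F8 | step 15 | 7,8,9-trihydroxylongipin-2-en-1-one (7-OH on the face of C4, 8-OH and 9-OH on the face of C11) | O[C@@H]1[C@@H](O)[C@@H](O)[C@@]2(C)[C@@H]3C(=O)C=C(C)[C@H]2[C@@H]3C1(C)C
F9 | step 15 | 7-hydroxy-8,9-(isopropylidenedioxy)longipin-2-en-1-one | O[C@@H]1[C@H]4OC(C)(C)O[C@H]4[C@@]2(C)[C@@H]3C(=O)C=C(C)[C@H]2[C@@H]3C1(C)C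
F10 | step 15 | 8,9-(isopropylidenedioxy)-1-oxolongipin-2-en-7-yl (2Z)-2-methylbut-2-enoate | C/C=C(/C)C(=O)O[C@@H]1[C@H]4OC(C)(C)O[C@H]4[C@@]2(C)[C@@H]3C(=O)C=C(C)[C@H]2[C@@H]3C1(C)C
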